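## Structural features

The target (C25H40O2) is a bicyclic terpenoid acid built on a trans-fused decalin. Ring A (C1–C5, C10) and ring B (C5–C10) share the C5–C10 bond, and labdane-type numbering is used throughout, with the side chain on C9 as C11–C15. Ring A holds three contiguous stereocentres, all S: quaternary C4 (β-methyl, α-oriented 4-methylpent-3-enyl chain), tertiary C5 (α-hydrogen) and the angular quaternary C10 (β-methyl). The two methyl groups are 1,3-syn-diaxial and H5 is anti to the C10 methyl. Ring B contains a tetrasubstituted C8=C9 alkene that carries the C8 methyl and, on C9, a CH2CH2 link to an (E)-β-methylacrylic acid (C13=C14, C15 acid). Apart from the carboxyl group the molecule is a hydrocarbon, so any auxiliary oxygen must be consumed or removed. The fragile groups are the three alkenes: the tri- and tetrasubstituted ones are prone to acid-induced migration, cation–olefin cyclisation and oxidation, and the enoic acid can lose its E geometry or deconjugate. The real difficulty is the C4 quaternary centre, whose two alkyl groups differ only at a distance, together with the absolute configuration of C10 and the hindered C8=C9 alkene next to C10. The key step exploits the fact that C10, C5 and C4 are the β-carbon, α-carbon and carbonyl carbon of 3-methylcyclohex-2-enone. C9–C10 and C5–C6 are then the bonds of a conjugate addition and an enolate alkylation, and the C4 carbonyl remains as the handle for the quaternary centre.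

## Logic of the disconnections

**25 from 24.** The C15–O bond of the acid is traced back to a methyl ester. The ester is what the alkyne carbometalation delivers, and it keeps the acidic proton out of the last C–C bond formations. There is no skeletal gain. The forward step must hydrolyse without E/Z or positional isomerisation of the enoate.

**24 from 22 (through 23).** The cuts are C13–CH3 and C14–C15, both on the C13=C14 alkene. Syn addition of methyl and a metal across a terminal alkyne, followed by acylation, is the most dependable source of an (E)-trisubstituted enoate. The stereodefined five-carbon terminus shrinks to a butynyl group. The forward step must place methyl on C13 and leave the other two alkenes alone.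

**22 from 18 and 19 (through 21 and 20).** The cut is C9–C11, an sp2–sp3 bond and the only link between side chain and ring B. The tetrasubstituted alkene is then never made by elimination, so no alkene regioisomers arise, and the chain comes from a commercial four-carbon bromide with a silyl-capped alkyne. The forward step is a cross-coupling at a tetrasubstituted, neopentyl-like vinyl position and must outrun β-hydride elimination.

**18 from 16 (through 17).** The C9–O bond of the enol triflate is traced back to the C9 ketone. Because C10 is quaternary, the ketone can enolise only towards C8, so the position of the double bond is automatic and the C8 stereocentre of 16 needs no control. The forward step needs complete deprotonation at a hindered tertiary α-carbon.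

**16 from 15.** The cut is the terminal C=C of the chain on C4. An isopropylidene terminus is the retron of a phosphorus ylide olefination and has no geometry to control. The chain shortens to a propanal arm, which is the adduct of a C4 radical with an enal. The forward step must select the aldehyde over the C9 ketone.

**15 from 12 (through 13 and 14).** The cut is the bond from C4 to the first chain carbon. C4 has no neighbouring activating group, so it is best made as a tertiary radical, generated from the half-oxalate of a tertiary alcohol and trapped by an electron-poor alkene. The quaternary stereocentre is reduced to a carbinol whose configuration does not matter. The forward step must generate the radical efficiently and bond on the α face, anti to the C10 methyl.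

**12 from 10 (through 11).** The cut is C8–CH3. In enone 10 the C8=C9 enolate can be formed regiospecifically by conjugate reduction and then methylated. The methyl therefore need not be present during ring formation, which is why a masked acetyl group suffices in the key step. The forward step needs 1,4-selective hydride delivery and clean C-monomethylation beside a free tertiary hydroxyl.

**10 from 7 (through 9 and 8).** The cut is C7=C8 (aldol condensation), and the C9 ketone and C7 aldehyde are then traced to two terminal alkenes. C8 is the methyl of an acetyl group and C7 an aldehyde in a 1,5-relationship, which is ideal for six-ring closure. Ring B disappears and a monocyclic ring A with two alkenyl arms remains. The forward ring closure must work on a substrate whose aldehyde is partly held as a lactol.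

**7 from 6.** The cut is C4–CH3, from methyl carbinol back to ketone. Adding the methyl before ring B is built removes the only group that acidifies C5–H, so the future ring-fusion centre is locked early. C4 returns to the carbonyl of the starting enone. The forward step needs 1,2-addition without enolisation.

**6 from 3, 2 and 4 (through 5).** The cuts are C9–C10 and C5–C6. Both bonds radiate from the β- and α-carbons of an enone whose β-methyl is the C10 methyl. Two stereocentres and thirteen of the twenty-five carbons come from three small fragments in one operation. The forward step needs enantiofacial control at a fully substituted β-carbon and regio- and diastereoselective trapping of the enolate.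

**2 from 1.** The C–Mg bond is traced to the vinylic bromide. The only demand is an ether solution suitable for the copper-catalysed step.

## Other disconnections considered

**Alternative 1:** Ring A is cut at C1–C10 and C4–C5, so that ring A is grafted onto a preformed ring B. In the forward direction a chiral Lewis acid would catalyse the [4+2] cycloaddition of quinone A1 with silyloxydiene A2, the nucleophilic diene terminus bonding to the methyl-bearing quinone carbon, to give the cis-fused endo adduct A3.
- In its favour: ring A and quaternary C10 arise in one catalytic, convergent step from two very simple partners. Ring B arrives with the C8 methyl and a C9 carbonyl in place; on this point A3 is better than 6, which needs ozonolysis, aldol closure and a reductive methylation to reach the same pattern.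
- Against it here: a suprafacial endo addition necessarily gives the cis ring fusion, so C5 has to be epimerised through the C6 ketone, and the thermodynamic preference of such a 10-methyl decalone is not expected to be large. C4 arrives as a methyl-bearing CH with the methyl on the α face, so the quaternary centre is still to be built, and the enol ether oxygen sits at C2, not next to C4. Two oxygens (C2, C6) are surplus and must be removed.
- Comparison: on C10 the two plans are equals, both being catalytic asymmetric steps with close precedent. On ring B substitution A3 is ahead. On C4 and C5 the chosen plan is ahead, because 6 has C5 trans to C9 from the same operation and the carbonyl exactly at C4. Mechanistically the concerted cycloaddition is the more predictable in regio- and enantiocontrol, but its intrinsic cis outcome is mismatched with the target. In step count the deoxygenations and the C4/C5 corrections are expected to cancel the saving in ring B, so the length would be equal or somewhat greater.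

**Alternative 2:** Both rings are cut at once, at C3–C4 and C5–C10. In the forward direction trienone A4, in which an (E)-configured β,β-disubstituted enone (C4=C5) is tethered through C6–C9 to a C10=C1–C2=C3 diene, would undergo a thermal or Lewis-acid-promoted intramolecular Diels–Alder reaction to octalinone A5.
- In its favour: the whole decalin, both quaternary centres and C5 come from one step. The homoprenyl chain is already in the acyl part of A4, and the C4/C5 relationship follows stereospecifically from the (E) alkene geometry. On C4 this is better than the chosen plan, which needs a radical sequence resting on a face-selectivity argument.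
- Against it here: one new bond ends on a fully substituted diene terminus and the other on a β,β-disubstituted enone carbon, so two quaternary carbons form in a single cycloaddition. That high barrier invites 1,5-hydrogen shifts of the diene, ene reactions and polymerisation. Absolute control rests on a preset C9 silyloxy stereocentre that must be made enantioselectively and later sacrificed, and the trans fusion needs one specific endo/exo mode. Afterwards the C6 ketone is surplus, the C1=C2 alkene must be reduced beside the prenyl-type alkene, and C8 still lacks its methyl, so the ring B endgame is the same as in the chosen plan.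
- Comparison: structurally A5 maps more of the target than 6, since C4 is complete. Mechanistically the chosen step consists of two polar bond formations with close precedent, while the cycloaddition is sterically extreme. Step economy after the key step is equal or slightly better for A5, but A4 needs a multi-step asymmetric assembly whereas 6 is reached in two steps. Overall the lengths are comparable and the chosen plan carries less risk.

**Alternative 3:** Ring B is cut at C8=C9. In the forward direction the meso triene A6 (ring A with cis methyl/vinyl pairs on C4 and C10, and a silyloxy group and a 3-methylbut-3-enyl arm on C5) would be desymmetrised by a chiral molybdenum alkylidene catalyst. Metathesis of the 1,1-disubstituted alkene of the arm with one of the two enantiotopic vinyl groups closes ring B as A7.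
- In its favour: C4 and C10 are fixed together in one catalyst-controlled step from an achiral precursor, and the C8 methyl is in place. The α-vinyl group on C4 is a direct handle for the homoprenyl chain (hydroboration, then sp3–sp2 coupling), so the C4 configuration would be settled with more certainty than by a radical addition. On C4 configuration and C8 substitution this plan is better than the chosen one.
- Against it here: C9 is left as an unsubstituted alkene CH, so attaching the side chain needs a change of oxidation level and a new C–C bond at a neopentyl position. The C5 silyloxy group must be replaced by hydrogen with trans stereochemistry between two quaternary carbons, a tertiary deoxygenation of uncertain facial outcome. Closing a trisubstituted ring alkene next to a quaternary carbon from a 1,1-disubstituted olefin is at the limit of such catalysts, which are also air-sensitive. A6 itself needs a diastereoselective construction of two quaternary centres and addition of an organometallic to a ketone flanked by both.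
- Comparison: structurally A7 carries C4 and C8 further than 6 but is worse at C5 and C9. Mechanistically both are catalyst-controlled asymmetric steps of a known class, the conjugate addition being the more robust for hindered centres. In step economy the precursor synthesis and the C5/C9 corrections would make this plan longer.

Key step: step 2

Assumption: the chiral imidazolinium salt (carbene precursor, either enantiomer accessible) is treated as an available catalyst component and not counted as a step; the enantiomer is taken that directs the isopropenyl group to the Si face of the β-carbon of 3.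

Remark: compounds 7–14 are drawn as the expected major C4 epimer and 12–16 as the expected major C8 epimer. Both centres are erased later (C4 in step 9, C8 in step 11), so epimer mixtures converge and need not be separated.

Remark: the configuration of 6 was checked against the target. Ring carbon 3 of 6 is C10 (S in both) and ring carbon 2 is C5, which is R in 6 and S in the target only because the CIP rank of C4 changes; no structure needed correction.

## Route

**Step 1**
Reactants: 1 2-bromopropene
Product: 2 isopropenylmagnesium bromide
Conditions: Mg, I2 (cat.), Et2O, reflux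
Reagents that add atoms: magnesium, [Mg]
Why: Grignard formation by insertion of magnesium into the vinylic C–Br bond; an ether solution is prepared because it suits the copper-catalysed addition that follows.

**Step 2**
Reactants: 3 3-methylcyclohex-2-en-1-one; 2 isopropenylmagnesium bromide; 4 allyl bromide
Product: 6 (2R,3S)-3-methyl-3-(prop-1-en-2-yl)-2-(prop-2-en-1-yl)cyclohexan-1-one, via magnesium enolate 5 (not isolated)
Conditions: Cu(OTf)2 (3 mol %), chiral imidazolinium chloride (4 mol %), Et2O, −30 °C; then 4, DMPU, −30 °C → rt
Reagents that add atoms: none
Why: Cu(OTf)2 is reduced by 2 to monovalent copper, which is bound by the carbene formed from the imidazolinium salt and transmetalated to an isopropenyl–copper species. This forms a π-complex with 3, adds at the β-carbon to give a trivalent copper intermediate and reductively eliminates, making C9–C10; the closest known reaction type is the copper-catalysed asymmetric conjugate addition of Grignard reagents to β-substituted cyclohexenones with enolate trapping. No ring is closed, ring A being the enone ring itself. C10 is controlled by the chiral ligand, whose enantiomer is chosen for attack on the Si face of the β-carbon, which gives the S centre. The regiodefined magnesium enolate 5 is then C-allylated by 4 in an SN2 reaction assisted by DMPU, and C5 is controlled by the substrate: the electrophile enters anti to the bulkier isopropenyl group, so allyl and isopropenyl are trans, the relationship that becomes the trans ring fusion. The step needs 1,4- over 1,2-addition (copper catalysis, slow addition), allylation at C5 and not at C3 (trapping of the kinetically formed enolate before proton transfer) and C- over O-alkylation (soft allylic bromide). C5 stays epimerisable in 6, so a cis component can be equilibrated with base and recycled.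

**Step 3**
Reactants: 6 (2R,3S)-3-methyl-3-(prop-1-en-2-yl)-2-(prop-2-en-1-yl)cyclohexan-1-one
Product: 7 (1S,2R,3S)-1,3-dimethyl-3-(prop-1-en-2-yl)-2-(prop-2-en-1-yl)cyclohexan-1-ol
Conditions: MeMgBr, CeCl3, THF, −78 → 0 °C
Reagents that add atoms: methylmagnesium bromide, C[Mg]Br
Why: Organocerium-type 1,2-addition (Grignard reagent with CeCl3) to a hindered, enolisable ketone; the weakly basic reagent should suppress enolisation and with it epimerisation of C5. Attack is expected on the face away from the axial C10 methyl (4β-alcohol), but the C4 configuration is immaterial because C4 becomes a radical in step 9. Once C4 is sp3, C5 is no longer α to a carbonyl and the trans relationship set in step 2 is locked.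

**Step 4**
Reactants: 7 (1S,2R,3S)-1,3-dimethyl-3-(prop-1-en-2-yl)-2-(prop-2-en-1-yl)cyclohexan-1-ol
Product: 9 2-[(1R,2S,6S)-2-acetyl-6-hydroxy-2,6-dimethylcyclohexyl]acetaldehyde, via bis-ozonide 8 (not isolated)
Conditions: O3, CH2Cl2, −78 °C; PPh3, −78 °C → rt
Reagents that add atoms: ozone, [O-][O+]=O
Why: Ozonolysis of both terminal alkenes with reductive work-up turns isopropenyl into the C9 acetyl group (its methyl is C8) and allyl into the C7 aldehyde. The γ-hydroxy aldehyde 9 is expected to rest largely as its five-membered lactol, with which it is in ring–chain equilibrium.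

**Step 5**
Reactants: 9 2-[(1R,2S,6S)-2-acetyl-6-hydroxy-2,6-dimethylcyclohexyl]acetaldehyde
Product: 10 (4aR,5S,8aS)-5-hydroxy-5,8a-dimethyl-4a,5,6,7,8,8a-hexahydronaphthalen-1(4H)-one
Conditions: KOH, MeOH/H2O, rt
Reagents that add atoms: none
Why: Base-mediated intramolecular aldol condensation: the lactol opens, the methyl ketone enolate (C8) adds to the C7 aldehyde in a 6-(enolexo)-exo-trig closure and E1cB dehydration drives the sequence to the ring B enone; the other aldol modes are reversible or would give strained rings. No stereocentre is formed and none can epimerise, so the trans ring fusion follows from step 2.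

**Step 6**
Reactants: 10 (4aR,5S,8aS)-5-hydroxy-5,8a-dimethyl-4a,5,6,7,8,8a-hexahydronaphthalen-1(4H)-one
Product: 12 (2R,4aR,5S,8aS)-5-hydroxy-2,5,8a-trimethyloctahydronaphthalen-1(2H)-one, via lithium enolate 11 (not isolated)
Conditions: LiBH(s-Bu)3 (1.2 equiv), THF, −78 °C; MeI, −78 °C → rt
Reagents that add atoms: iodomethane, CI
Why: Reductive alkylation: the bulky borohydride delivers hydride to C7 of the β-unsubstituted cyclohexenone (1,2-attack at C9 is blocked by quaternary C10), giving the C8=C9 enolate 11 regiospecifically, and iodomethane alkylates it at C8. The tertiary hydroxyl is too weak an acid to quench the enolate. The C8 methyl is expected equatorial (α), but this centre is erased in step 11.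

**Step 7**
Reactants: 12 (2R,4aR,5S,8aS)-5-hydroxy-2,5,8a-trimethyloctahydronaphthalen-1(2H)-one
Product: 13 methyl (1S,4aS,6R,8aR)-1,4a,6-trimethyl-5-oxodecahydronaphthalen-1-yl oxalate
Conditions: ClC(O)CO2Me, Et3N, DMAP, CH2Cl2, 0 °C → rt
Reagents that add atoms: methyl chlorooxoacetate, COC(=O)C(Cl)=O
Why: DMAP-catalysed acylation of the tertiary alcohol by a highly electrophilic acid chloride gives the mixed oxalate diester; the hindered C9 ketone is inert.

**Step 8**
Reactants: 13 methyl (1S,4aS,6R,8aR)-1,4a,6-trimethyl-5-oxodecahydronaphthalen-1-yl oxalate
Product: 14 cesium 2-oxo-2-{[(1S,4aS,6R,8aR)-1,4a,6-trimethyl-5-oxodecahydronaphthalen-1-yl]oxy}acetate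
Conditions: CsOH (1.0 equiv), THF/H2O, rt
Reagents that add atoms: cesium hydroxide, [Cs+].[OH-]
Why: One equivalent of hydroxide saponifies the unhindered methyl ester of the mixed oxalate selectively, the tertiary alkyl ester being shielded; the cesium half-oxalate is the stable radical precursor.

**Step 9**
Reactants: 14 cesium 2-oxo-2-{[(1S,4aS,6R,8aR)-1,4a,6-trimethyl-5-oxodecahydronaphthalen-1-yl]oxy}acetate
Product: 15 3-[(1S,4aS,6R,8aS)-1,4a,6-trimethyl-5-oxodecahydronaphthalen-1-yl]propanal
Conditions: acrolein, Ir[dF(CF3)ppy]2(dtbbpy)PF6 (1 mol %), H2O, DME/DMF 3:1, blue LEDs, 60 °C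
Reagents that add atoms: acrolein, C=CC=O
Why: Photoredox decarboxylative Giese addition: the excited trivalent iridium complex oxidises the oxalate, loss of two CO2 gives the tertiary C4 radical, this adds to acrolein, and the α-formyl radical is reduced by divalent iridium and protonated by water. C4 is set by the substrate: in the rigid trans-decalin the β face of the planar radical is blocked by the syn-axial C10 methyl, so the acceptor bonds on the α face, leaving the chain equatorial (α) and the C4 methyl axial (β), which is S at C4.

**Step 10**
Reactants: 15 3-[(1S,4aS,6R,8aS)-1,4a,6-trimethyl-5-oxodecahydronaphthalen-1-yl]propanal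
Product: 16 (2R,4aS,5S,8aS)-2,5,8a-trimethyl-5-(4-methylpent-3-en-1-yl)octahydronaphthalen-1(2H)-one
Conditions: i-PrPPh3I, n-BuLi, THF, 0 °C; then 15, −78 °C → rt
Reagents that add atoms: isopropyltriphenylphosphonium iodide, CC(C)[P+](c1ccccc1)(c1ccccc1)c1ccccc1.[I-]
Why: Wittig olefination with the unstabilised isopropylidene ylide converts the aldehyde into the terminal trisubstituted alkene, which has no geometry to control. The C9 ketone, between a quaternary and a tertiary carbon, is too hindered to react.

**Step 11**
Reactants: 16 (2R,4aS,5S,8aS)-2,5,8a-trimethyl-5-(4-methylpent-3-en-1-yl)octahydronaphthalen-1(2H)-one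
Product: 18 (4aS,5S,8aS)-2,5,8a-trimethyl-5-(4-methylpent-3-en-1-yl)-3,4,4a,5,6,7,8,8a-octahydronaphthalen-1-yl trifluoromethanesulfonate, via potassium enolate 17 (not isolated)
Conditions: KN(SiMe3)2, THF, −78 → 0 °C; PhNTf2, −78 °C → rt
Reagents that add atoms: N-phenylbis(trifluoromethanesulfonimide), O=S(=O)(N(c1ccccc1)S(=O)(=O)C(F)(F)F)C(F)(F)F
Why: Because C10 is quaternary the ketone can enolise only towards C8, so O-sulfonylation of enolate 17 gives the tetrasubstituted C8=C9 enol triflate as one regioisomer and erases the C8 stereocentre.

**Step 12**
Reactants: 18 (4aS,5S,8aS)-2,5,8a-trimethyl-5-(4-methylpent-3-en-1-yl)-3,4,4a,5,6,7,8,8a-octahydronaphthalen-1-yl trifluoromethanesulfonate; 19 (4-bromobut-1-yn-1-yl)trimethylsilane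
Product: 21 trimethyl{4-[(4aS,5S,8aS)-2,5,8a-trimethyl-5-(4-methylpent-3-en-1-yl)-3,4,4a,5,6,7,8,8a-octahydronaphthalen-1-yl]but-1-yn-1-yl}silane, via organozinc bromide 20 (not isolated)
Conditions: 19, Zn, LiCl, THF, 50 °C; then 18, Pd(dppf)Cl2 (5 mol %), THF/NMP, 60 °C
Reagents that add atoms: none
Why: Zinc insertion into the primary bromide gives organozinc 20; Negishi coupling (oxidative addition of zerovalent palladium into the C9–O bond, transmetalation, reductive elimination) forms the C9–C11 sp2–sp3 bond. The wide-bite-angle ferrocenyl diphosphine favours reductive elimination over β-hydride elimination, and the silyl cap keeps an alkyne C–H from quenching the organozinc.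

**Step 13**
Reactants: 21 trimethyl{4-[(4aS,5S,8aS)-2,5,8a-trimethyl-5-(4-methylpent-3-en-1-yl)-3,4,4a,5,6,7,8,8a-octahydronaphthalen-1-yl]but-1-yn-1-yl}silane
Product: 22 (4aS,5S,8aS)-1-(but-3-yn-1-yl)-2,5,8a-trimethyl-5-(4-methylpent-3-en-1-yl)-3,4,4a,5,6,7,8,8a-octahydronaphthalene
Conditions: K2CO3, MeOH, rt
Reagents that add atoms: none
Why: Base-catalysed methanolysis of the C(sp)–Si bond frees the terminal alkyne; nothing else in the molecule reacts.

**Step 14**
Reactants: 22 (4aS,5S,8aS)-1-(but-3-yn-1-yl)-2,5,8a-trimethyl-5-(4-methylpent-3-en-1-yl)-3,4,4a,5,6,7,8,8a-octahydronaphthalene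
Product: 24 methyl (2E)-3-methyl-5-[(4aS,5S,8aS)-2,5,8a-trimethyl-5-(4-methylpent-3-en-1-yl)-3,4,4a,5,6,7,8,8a-octahydronaphthalen-1-yl]pent-2-enoate, via alkenylalane 23 (not isolated)
Conditions: AlMe3, Cp2ZrCl2, CH2Cl2, 0 °C → rt; ClCO2Me, rt
Reagents that add atoms: trimethylaluminium, C[Al](C)C; methyl chloroformate, COC(Cl)=O
Why: Zirconium-catalysed methylalumination (Negishi carboalumination) adds methyl and aluminium syn across the terminal alkyne with methyl on the internal carbon C13; alkenylalane 23 is then acylated by the chloroformate with retention, which fixes the E geometry of C13=C14. The tri- and tetrasubstituted alkenes are inert to the reagent.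

**Step 15**
Reactants: 24 methyl (2E)-3-methyl-5-[(4aS,5S,8aS)-2,5,8a-trimethyl-5-(4-methylpent-3-en-1-yl)-3,4,4a,5,6,7,8,8a-octahydronaphthalen-1-yl]pent-2-enoate
Product: 25 (2E)-3-methyl-5-[(4aS,5S,8aS)-2,5,8a-trimethyl-5-(4-methylpent-3-en-1-yl)-3,4,4a,5,6,7,8,8a-octahydronaphthalen-1-yl]pent-2-enoic acid
Conditions: LiOH, THF/MeOH/H2O, 50 °C; aq HCl
Reagents that add atoms: lithium hydroxide, [Li+].[OH-]
Why: Saponification of the methyl ester followed by acidification; the β,β-disubstituted (E)-enoate should keep its geometry and position under these conditions.

## Compound list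

1 | 2-bromopropene | C=C(C)Br | starting material
2 | isopropenylmagnesium bromide (prop-1-en-2-ylmagnesium bromide) | C=C(C)[Mg]Br | intermediate
3 | 3-methylcyclohex-2-en-1-one | CC1=CC(=O)CCC1 | starting material
4 | allyl bromide (3-bromoprop-1-ene) | C=CCBr | starting material
5 | bromomagnesium (3S)-3-methyl-3-(prop-1-en-2-yl)cyclohex-1-en-1-olate | C=C(C)[C@]1(C)C=C(O[Mg]Br)CCC1 | intermediate
6 | (2R,3S)-3-methyl-3-(prop-1-en-2-yl)-2-(prop-2-en-1-yl)cyclohexan-1-one (allyl trans to isopropenyl) | O=C1CCC[C@](C)(C(C)=C)[C@H]1CC=C | intermediate
7 | (1S,2R,3S)-1,3-dimethyl-3-(prop-1-en-2-yl)-2-(prop-2-en-1-yl)cyclohexan-1-ol | C[C@]1(O)CCC[C@](C)(C(C)=C)[C@H]1CC=C | intermediate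
8 | bis-ozonide of 7: (1S,2R,3S)-1,3-dimethyl-3-(3-methyl-1,2,4-trioxolan-3-yl)-2-(1,2,4-trioxolan-3-ylmethyl)cyclohexan-1-ol (trioxolane carbons as epimer mixtures) | C[C@]1(O)CCC[C@](C)(C2(C)OCOO2)[C@H]1CC3OCOO3 | intermediate
9 | 2-[(1R,2S,6S)-2-acetyl-6-hydroxy-2,6-dimethylcyclohexyl]acetaldehyde (in ring–chain equilibrium with its lactol) | C[C@]1(O)CCC[C@](C)(C(C)=O)[C@H]1CC=O | intermediate
10 | (4aR,5S,8aS)-5-hydroxy-5,8a-dimethyl-4a,5,6,7,8,8a-hexahydronaphthalen-1(4H)-one (trans-fused; 4β-OH, 10β-Me, 5α-H) | C[C@]1(O)CCC[C@]2(C)C(=O)C=CC[C@@H]12 | intermediate
11 | lithium (4aR,5S,8aS)-5-hydroxy-5,8a-dimethyl-3,4,4a,5,6,7,8,8a-octahydronaphthalen-1-olate | C[C@]1(O)CCC[C@]2(C)C(O[Li])=CCC[C@@H]12 | intermediate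
12 | (2R,4aR,5S,8aS)-5-hydroxy-2,5,8a-trimethyloctahydronaphthalen-1(2H)-one | C[C@]1(O)CCC[C@]2(C)C(=O)[C@H](C)CC[C@@H]12 | intermediate
13 | methyl (1S,4aS,6R,8aR)-1,4a,6-trimethyl-5-oxodecahydronaphthalen-1-yl oxalate | COC(=O)C(=O)O[C@@]1(C)CCC[C@]2(C)C(=O)[C@H](C)CC[C@@H]12 | intermediate
14 | cesium 2-oxo-2-{[(1S,4aS,6R,8aR)-1,4a,6-trimethyl-5-oxodecahydronaphthalen-1-yl]oxy}acetate | [Cs+].[O-]C(=O)C(=O)O[C@@]1(C)CCC[C@]2(C)C(=O)[C@H](C)CC[C@@H]12 | intermediate
15 | 3-[(1S,4aS,6R,8aS)-1,4a,6-trimethyl-5-oxodecahydronaphthalen-1-yl]propanal (chain 4α, methyl 4β) | O=CCC[C@]1(C)CCC[C@]2(C)C(=O)[C@H](C)CC[C@@H]12 | intermediate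
16 | (2R,4aS,5S,8aS)-2,5,8a-trimethyl-5-(4-methylpent-3-en-1-yl)octahydronaphthalen-1(2H)-one | CC(C)=CCC[C@]1(C)CCC[C@]2(C)C(=O)[C@H](C)CC[C@@H]12 | intermediate
17 | potassium (4aS,5S,8aS)-2,5,8a-trimethyl-5-(4-methylpent-3-en-1-yl)-3,4,4a,5,6,7,8,8a-octahydronaphthalen-1-olate | CC(C)=CCC[C@]1(C)CCC[C@]2(C)C(O[K])=C(C)CC[C@@H]12 | intermediate
18 | (4aS,5S,8aS)-2,5,8a-trimethyl-5-(4-methylpent-3-en-1-yl)-3,4,4a,5,6,7,8,8a-octahydronaphthalen-1-yl trifluoromethanesulfonate | CC(C)=CCC[C@]1(C)CCC[C@]2(C)C(OS(=O)(=O)C(F)(F)F)=C(C)CC[C@@H]12 | intermediate
19 | (4-bromobut-1-yn-1-yl)trimethylsilane | C[Si](C)(C)C#CCCBr | starting material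
20 | [4-(trimethylsilyl)but-3-yn-1-yl]zinc bromide | C[Si](C)(C)C#CCC[Zn]Br | intermediate
21 | trimethyl{4-[(4aS,5S,8aS)-2,5,8a-trimethyl-5-(4-methylpent-3-en-1-yl)-3,4,4a,5,6,7,8,8a-octahydronaphthalen-1-yl]but-1-yn-1-yl}silane | CC(C)=CCC[C@]1(C)CCC[C@]2(C)C(CCC#C[Si](C)(C)C)=C(C)CC[C@@H]12 | intermediate
22 | (4aS,5S,8aS)-1-(but-3-yn-1-yl)-2,5,8a-trimethyl-5-(4-methylpent-3-en-1-yl)-3,4,4a,5,6,7,8,8a-octahydronaphthalene | CC(C)=CCC[C@]1(C)CCC[C@]2(C)C(CCC#C)=C(C)CC[C@@H]12 | intermediate
23 | dimethyl{(1E)-2-methyl-4-[(4aS,5S,8aS)-2,5,8a-trimethyl-5-(4-methylpent-3-en-1-yl)-3,4,4a,5,6,7,8,8a-octahydronaphthalen-1-yl]but-1-en-1-yl}alumane | CC(C)=CCC[C@]1(C)CCC[C@]2(C)C(CC/C(C)=C/[Al](C)C)=C(C)CC[C@@H]12 | intermediate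
24 | methyl (2E)-3-methyl-5-[(4aS,5S,8aS)-2,5,8a-trimethyl-5-(4-methylpent-3-en-1-yl)-3,4,4a,5,6,7,8,8a-octahydronaphthalen-1-yl]pent-2-enoate | CC(C)=CCC[C@]1(C)CCC[C@]2(C)C(CC/C(C)=C/C(=O)OC)=C(C)CC[C@@H]12 | intermediate
25 | (2E)-3-methyl-5-[(4aS,5S,8aS)-2,5,8a-trimethyl-5-(4-methylpent-3-en-1-yl)-3,4,4a,5,6,7,8,8a-octahydronaphthalen-1-yl]pent-2-enoic acid (4S,5S,10S in labdane-type numbering) | CC(C)=CCC[C@]1(C)CCC[C@]2(C)C(CC/C(C)=C/C(=O)O)=C(C)CC[C@@H]12 | target

## Step count and least certain steps

Total: 15 steps. Longest linear sequence: 15 steps from 1 to 25 (14 from 3). The only branch is the zinc reagent 20, which is made in the flask from commercial 19.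

**Step 2 (key step).** The magnesium enolate 5 sits next to the new quaternary carbon and may alkylate slowly. Proton transfer between enolate and product would then erode regiocontrol (allylation on the C3 side, double allylation), and the facial preference anti to isopropenyl may be only moderate because methyl and isopropenyl differ little in size. The enantioselectivity of alkenyl Grignard additions is also sensitive to solvent and addition rate. Fallback, setting out from enolate 5: quench with allyl chloroformate instead of 4 to give allyl (3S)-3-methyl-3-(prop-1-en-2-yl)cyclohex-1-en-1-yl carbonate F1, which is isolated. Treatment with Pd(PPh3)4 in THF then effects decarboxylative Tsuji allylation through a π-allyl/enolate ion pair formed by zerovalent palladium; this pair recombines regiospecifically at C5 and returns to 6. A cis isomer, if formed, can be equilibrated with base and recycled, since C5 is still epimerisable at that stage.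

**Step 5.** The aldehyde of 9 is largely tied up as a lactol, so the concentration of free aldehyde is low and ring closure may be slow; intermolecular aldol oligomerisation could then compete. Fallback, setting out from 7: silylate the tertiary hydroxyl (Et3SiOTf, 2,6-lutidine) to the triethylsilyl ether F2. Ozonolysis through its bis-ozonide F3 with PPh3 work-up gives the silyl-protected keto aldehyde F4, which cannot form a lactol. Aldol condensation with KOH in methanol gives the silyl-protected enone F5, and Bu4NF in THF removes the silyl group to return to 10.

**Step 6.** Hydride delivery may not be fully 1,4-selective, and proton exchange between product and enolate could lead to double methylation at C8 or to O-methylation of the C4 alkoxide. Fallback, setting out from 10: hydrogenate the enone alkene (H2, Pd/C, EtOAc) to the saturated hydroxy ketone F6. Deprotonation with LiN(i-Pr)2 (2.2 equiv) gives the dilithium alkoxide enolate F7 (only C8 can enolise), and iodomethane returns to 12.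

**Step 9.** Capture of the tertiary radical by acrolein may be inefficient, because the volatile enal tends to oligomerise under the warm, mildly basic photochemical conditions; the radical would then be lost to reduction or disproportionation. Incomplete α-face selectivity is the second concern. Fallback, setting out from 14: use methyl acrylate as the acceptor under the same photoredox conditions to give the keto ester F8. Reduction of both carbonyl groups with LiAlH4 gives the diol F9, and Swern oxidation of both hydroxyls returns to 15; the C8 configuration is again immaterial.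

**Step 12.** Oxidative addition and transmetalation at the tetrasubstituted triflate next to C10 may be slow, which lets β-hydride elimination of the alkylpalladium intermediate or simple reduction of the triflate compete. Fallback, setting out from 18: methoxycarbonylation (Pd(OAc)2, dppf, CO, MeOH, Et3N, DMF) gives the conjugated methyl ester F10. Reduction with i-Bu2AlH gives the allylic alcohol F11, and CBr4/PPh3 gives the allylic bromide F12. SN2 displacement by lithiated 1-(trimethylsilyl)propyne (n-BuLi, THF, −78 °C) forms the C11–C12 bond and returns to 21.

## Further compounds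

F1 | step 2 | allyl (3S)-3-methyl-3-(prop-1-en-2-yl)cyclohex-1-en-1-yl carbonate | C=CCOC(=O)OC1=C[C@@](C)(C(C)=C)CCC1
F2 | step 5 | triethyl{[(1S,2R,3S)-1,3-dimethyl-3-(prop-1-en-2-yl)-2-(prop-2-en-1-yl)cyclohexyl]oxy}silane | C[C@]1(O[Si](CC)(CC)CC)CCC[C@](C)(C(C)=C)[C@H]1CC=C
F3 | step 5 | bis-ozonide of F2 (both alkenes as 1,2,4-trioxolanes) | C[C@]1(O[Si](CC)(CC)CC)CCC[C@](C)(C2(C)OCOO2)[C@H]1CC3OCOO3
F4 | step 5 | 2-[(1R,2S,6S)-2-acetyl-2,6-dimethyl-6-(triethylsilyloxy)cyclohexyl]acetaldehyde | C[C@]1(O[Si](CC)(CC)CC)CCC[C@](C)(C(C)=O)[C@H]1CC=O
F5 | step 5 | (4aR,5S,8aS)-5,8a-dimethyl-5-(triethylsilyloxy)-4a,5,6,7,8,8a-hexahydronaphthalen-1(4H)-one | C[C@]1(O[Si](CC)(CC)CC)CCC[C@]2(C)C(=O)C=CC[C@@H]12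
F6 | step 6 | (4aR,5S,8aS)-5-hydroxy-5,8a-dimethyloctahydronaphthalen-1(2H)-one | C[C@]1(O)CCC[C@]2(C)C(=O)CCC[C@@H]12
F7 | step 6 | dilithium alkoxide enolate of F6 | C[C@]1(O[Li])CCC[C@]2(C)C(O[Li])=CCC[C@@H]12
F8 | step 9 | methyl 3-[(1S,4aS,6R,8aS)-1,4a,6-trimethyl-5-oxodecahydronaphthalen-1-yl]propanoate | COC(=O)CC[C@]1(C)CCC[C@]2(C)C(=O)[C@H](C)CC[C@@H]12
F9 | step 9 | 3-[5-hydroxy-1,4a,6-trimethyldecahydronaphthalen-1-yl]propan-1-ol (ring stereocentres as in F8, new carbinol as an epimer mixture) | OCCC[C@]1(C)CCC[C@]2(C)C(O)[C@H](C)CC[C@@H]12
F10 | step 12 | methyl (4aS,5S,8aS)-2,5,8a-trimethyl-5-(4-methylpent-3-en-1-yl)-3,4,4a,5,6,7,8,8a-octahydronaphthalene-1-carboxylate | CC(C)=CCC[C@]1(C)CCC[C@]2(C)C(C(=O)OC)=C(C)CC[C@@H]12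
F11 | step 12 | [(4aS,5S,8aS)-2,5,8a-trimethyl-5-(4-methylpent-3-en-1-yl)-3,4,4a,5,6,7,8,8a-octahydronaphthalen-1-yl]methanol | CC(C)=CCC[C@]1(C)CCC[C@]2(C)C(CO)=C(C)CC[C@@H]12
F12 | step 12 | (4aS,5S,8aS)-1-(bromomethyl)-2,5,8a-trimethyl-5-(4-methylpent-3-en-1-yl)-3,4,4a,5,6,7,8,8a-octahydronaphthalene | CC(C)=CCC[C@]1(C)CCC[C@]2(C)C(CBr)=C(C)CC[C@@H]12
A1 | alternative 1 | 2,6-dimethyl-1,4-benzoquinone | CC1=CC(=O)C=C(C)C1=O
A2 | alternative 1 | (E)-tert-butyldimethyl(penta-1,3-dien-2-yloxy)silane | C/C=C/C(=C)O[Si](C)(C)C(C)(C)C
A3 | alternative 1 | cis-fused endo adduct: 7-(tert-butyldimethylsilyloxy)-2,5,8a-trimethyl-4a,5,8,8a-tetrahydronaphthalene-1,4-dione (10β-methyl, 5β-H, 4α-methyl in labdane-type numbering) | C[C@@H]1C=C(O[Si](C)(C)C(C)(C)C)C[C@]2(C)C(=O)C(C)=CC(=O)[C@H]12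
A4 | alternative 2 | (3E,5S,9E)-5-(tert-butyldimethylsilyloxy)-4,10,14-trimethylpentadeca-1,3,9,13-tetraen-8-one | C=C/C=C(\C)[C@@H](O[Si](C)(C)C(C)(C)C)CCC(=O)/C=C(\C)CCC=C(C)C
A5 | alternative 2 | trans-fused 6-oxo-9-silyloxy octalin with C1=C2 alkene, C4 (β-methyl, α-homoprenyl) and C10 (β-methyl) quaternary centres | CC(C)=CCC[C@]1(C)CC=C[C@]2(C)[C@@H](O[Si](C)(C)C(C)(C)C)CCC(=O)[C@@H]12
A6 | alternative 3 | meso-{[2,6-diethenyl-2,6-dimethyl-1-(3-methylbut-3-en-1-yl)cyclohexyl]oxy}trimethylsilane (vinyl groups cis to each other and to the silyloxy group) | C=C[C@]1(C)CCC[C@](C)(C=C)[C@@]1(O[Si](C)(C)C)CCC(C)=C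
A7 | alternative 3 | 5-ethenyl-2,5,8a-trimethyl-4a-(trimethylsilyloxy)-3,4,4a,5,6,7,8,8a-octahydronaphthalene (4α-vinyl, 4β-methyl, 5α-silyloxy, 10β-methyl in labdane-type numbering) | C=C[C@]1(C)CCC[C@]2(C)C=C(C)CC[C@@]12O[Si](C)(C)C
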